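**Retrosynthetic overview**
- The target is reached last by acid cleavage of the two MOM ethers of its 5,7-bis-MOM derivative.
- The 2H-pyran ring is the only ring built and is formed last: a phenol carrying a single free OH (para to the benzoyl group) condenses with 3-methylbut-2-enal in an intermolecular Knoevenagel-type aldol reaction that forms C4–C4a. The resulting ortho-quinone methide closes by oxa-6π electrocyclisation onto that one OH, which fixes the ring-fusion regiochemistry.
- The prenyl group comes from an aromatic Claisen rearrangement of the 1,1-dimethylallyl ether of the symmetric phenol (O-propargylation, then semi-hydrogenation).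
- The benzoyl group comes from ortho-lithiation between the two OMOM groups of a TIPS-protected 3,5-bis(methoxymethoxy)phenol, addition to benzaldehyde and oxidation.
- The aromatic core is phloroglucinol, desymmetrised by bis-MOM protection.

Assumption: the target has no stereocentre and no E/Z-isomeric double bond, so it is achiral and the single structure drawn is the only stereoisomer; only regiochemistry needs control.

**Route**

Step 1
Reactants: 1 benzene-1,3,5-triol (phloroglucinol)
Product: 2 3,5-bis(methoxymethoxy)phenol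
Conditions: NaH (2.0 equiv), MOMCl (2.0 equiv), DMF, 0 °C to rt; chromatography (expect about 40%, mono-ether recycled)
Reagents that add atoms: chloromethyl methyl ether (MOMCl), COCCl
Why: Williamson-type O-alkylation of the sodium phenoxides with the hard electrophile MOMCl gives a statistical mixture in which the bis-ether dominates at two equivalents and is separable from mono- and tris-ethers; no stereocentre is formed.

Step 2
Reactants: 2 3,5-bis(methoxymethoxy)phenol
Product: 3 [3,5-bis(methoxymethoxy)phenoxy]tri(propan-2-yl)silane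
Conditions: TIPSCl, imidazole, DMF, rt
Reagents that add atoms: chlorotri(propan-2-yl)silane (TIPSCl), CC(C)[Si](Cl)(C(C)C)C(C)C
Why: O-silylation of the only free phenol gives a bulky, base-stable, non-directing ether that masks the future pyran oxygen and shields its two flanking positions during lithiation.

Step 3
Reactants: 3 [3,5-bis(methoxymethoxy)phenoxy]tri(propan-2-yl)silane; 4 benzaldehyde
Product: 6 rac-[2,6-bis(methoxymethoxy)-4-{[tri(propan-2-yl)silyl]oxy}phenyl](phenyl)methanol, via aryllithium 5 (not isolated)
Conditions: n-BuLi (1.2 equiv), THF, 0 °C, 1 h; PhCHO, −78 °C to rt; then H2O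
Reagents that add atoms: none
Why: directed ortho-metalation occurs at the one position flanked by two chelating OMOM groups and the aryllithium adds 1,2 to the aldehyde; the carbinol centre forms as a racemate and is erased in step 4.

Step 4
Reactants: 6 rac-[2,6-bis(methoxymethoxy)-4-{[tri(propan-2-yl)silyl]oxy}phenyl](phenyl)methanol
Product: 7 [2,6-bis(methoxymethoxy)-4-{[tri(propan-2-yl)silyl]oxy}phenyl](phenyl)methanone
Conditions: Dess–Martin periodinane, CH2Cl2, 0 °C to rt
Reagents that add atoms: none
Why: Dess–Martin oxidation converts the hindered diaryl carbinol to the benzophenone under near-neutral conditions that leave MOM and TIPS ethers intact, removing the only stereocentre.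

Step 5
Reactants: 7 [2,6-bis(methoxymethoxy)-4-{[tri(propan-2-yl)silyl]oxy}phenyl](phenyl)methanone
Product: 8 [4-hydroxy-2,6-bis(methoxymethoxy)phenyl](phenyl)methanone
Conditions: TBAF, AcOH, THF, 0 °C
Reagents that add atoms: none
Why: fluoride-mediated desilylation (buffered with acetic acid) frees only the phenol para to the ketone, giving a symmetric phenol whose two ortho positions are equivalent.

Step 6
Reactants: 8 [4-hydroxy-2,6-bis(methoxymethoxy)phenyl](phenyl)methanone; 9 3-chloro-3-methylbut-1-yne
Product: 10 [2,6-bis(methoxymethoxy)-4-[(2-methylbut-3-yn-2-yl)oxy]phenyl](phenyl)methanone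
Conditions: DBU, CuCl2·2H2O (1 mol%), MeCN, 0 °C to rt
Reagents that add atoms: none
Why: CuCl2-catalysed propargylic etherification of the acidic phenoxide gives the tertiary aryl propargyl ether cleanly at low temperature, well below the onset of any sigmatropic rearrangement.

Step 7
Reactants: 10 [2,6-bis(methoxymethoxy)-4-[(2-methylbut-3-yn-2-yl)oxy]phenyl](phenyl)methanone
Product: 11 [2,6-bis(methoxymethoxy)-4-[(2-methylbut-3-en-2-yl)oxy]phenyl](phenyl)methanone
Conditions: H2 (1 atm), Pd/CaCO3 poisoned with Pb(OAc)2, quinoline, EtOAc, rt, stopped after 1 equiv H2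
Reagents that add atoms: none
Why: semi-hydrogenation over the poisoned Pd catalyst stops at the terminal alkene and does not touch the diaryl ketone or the aryl ethers.

Step 8
Reactants: 11 [2,6-bis(methoxymethoxy)-4-[(2-methylbut-3-en-2-yl)oxy]phenyl](phenyl)methanone
Product: 13 [4-hydroxy-2,6-bis(methoxymethoxy)-3-(3-methylbut-2-en-1-yl)phenyl](phenyl)methanone, via Claisen dienone 12 (not isolated)
Conditions: PhNEt2, 120 °C, 3 h
Reagents that add atoms: none
Why: the aromatic Claisen rearrangement (3,3-sigmatropic) delivers the vinyl terminus of the 1,1-dimethylallyl ether to one of the two equivalent ortho carbons, so a normal prenyl group results; the transient sp3 centre of dienone 12 is lost on tautomerisation to the phenol.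

Step 9
Reactants: 13 [4-hydroxy-2,6-bis(methoxymethoxy)-3-(3-methylbut-2-en-1-yl)phenyl](phenyl)methanone; 14 3-methylbut-2-enal
Product: 16 [5,7-bis(methoxymethoxy)-2,2-dimethyl-8-(3-methylbut-2-en-1-yl)-2H-chromen-6-yl](phenyl)methanone, via ortho-quinone methide 15 (not isolated)
Conditions: ethylenediammonium diacetate (20 mol%), 14 (2.5 equiv), xylene, 130 °C
Reagents that add atoms: none
Why: the phenol reacts as an aromatic enol through its only free ring carbon with the iminium-activated enal (intermolecular Knoevenagel-type aldol condensation); dehydration gives ortho-quinone methide 15, whose oxa-6π electrocyclisation can only use the single free oxygen, and no stereocentre is formed.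

Step 10
Reactants: 16 [5,7-bis(methoxymethoxy)-2,2-dimethyl-8-(3-methylbut-2-en-1-yl)-2H-chromen-6-yl](phenyl)methanone
Product: 17 [5,7-dihydroxy-2,2-dimethyl-8-(3-methylbut-2-en-1-yl)-2H-chromen-6-yl](phenyl)methanone
Conditions: HCl (1.25 M in MeOH), rt to 40 °C
Reagents that add atoms: none
Why: acid-catalysed acetal exchange removes both MOM ethers, which are activated by the ortho carbonyl group, under conditions mild enough to spare the prenyl and chromene alkenes.

**Compound list**
1 | benzene-1,3,5-triol (phloroglucinol) | Oc1cc(O)cc(O)c1 | starting material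
2 | 3,5-bis(methoxymethoxy)phenol | COCOc1cc(O)cc(OCOC)c1 | intermediate
3 | [3,5-bis(methoxymethoxy)phenoxy]tri(propan-2-yl)silane | COCOc1cc(O[Si](C(C)C)(C(C)C)C(C)C)cc(OCOC)c1 | intermediate
4 | benzaldehyde | O=Cc1ccccc1 | starting material
5 | [2,6-bis(methoxymethoxy)-4-{[tri(propan-2-yl)silyl]oxy}phenyl]lithium | [Li]c1c(OCOC)cc(O[Si](C(C)C)(C(C)C)C(C)C)cc1OCOC | intermediate
6 | rac-[2,6-bis(methoxymethoxy)-4-{[tri(propan-2-yl)silyl]oxy}phenyl](phenyl)methanol | OC(c1ccccc1)c1c(OCOC)cc(O[Si](C(C)C)(C(C)C)C(C)C)cc1OCOC | intermediate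
7 | [2,6-bis(methoxymethoxy)-4-{[tri(propan-2-yl)silyl]oxy}phenyl](phenyl)methanone | O=C(c1ccccc1)c1c(OCOC)cc(O[Si](C(C)C)(C(C)C)C(C)C)cc1OCOC | intermediate
8 | [4-hydroxy-2,6-bis(methoxymethoxy)phenyl](phenyl)methanone | O=C(c1ccccc1)c1c(OCOC)cc(O)cc1OCOC | intermediate
9 | 3-chloro-3-methylbut-1-yne | CC(C)(Cl)C#C | starting material
10 | [2,6-bis(methoxymethoxy)-4-[(2-methylbut-3-yn-2-yl)oxy]phenyl](phenyl)methanone | O=C(c1ccccc1)c1c(OCOC)cc(OC(C)(C)C#C)cc1OCOC | intermediate
11 | [2,6-bis(methoxymethoxy)-4-[(2-methylbut-3-en-2-yl)oxy]phenyl](phenyl)methanone | O=C(c1ccccc1)c1c(OCOC)cc(OC(C)(C)C=C)cc1OCOC | intermediate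
12 | 4-benzoyl-3,5-bis(methoxymethoxy)-6-(3-methylbut-2-en-1-yl)cyclohexa-2,4-dien-1-one (racemic) | O=C1C=C(OCOC)C(C(=O)c2ccccc2)=C(OCOC)C1CC=C(C)C | intermediate
13 | [4-hydroxy-2,6-bis(methoxymethoxy)-3-(3-methylbut-2-en-1-yl)phenyl](phenyl)methanone | O=C(c1ccccc1)c1c(OCOC)cc(O)c(CC=C(C)C)c1OCOC | intermediate
14 | 3-methylbut-2-enal | CC(C)=CC=O | starting material
15 | 4-benzoyl-3,5-bis(methoxymethoxy)-2-(3-methylbut-2-en-1-yl)-6-(3-methylbut-2-en-1-ylidene)cyclohexa-2,4-dien-1-one | O=C1C(CC=C(C)C)=C(OCOC)C(C(=O)c2ccccc2)=C(OCOC)C1=CC=C(C)C | intermediate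
16 | [5,7-bis(methoxymethoxy)-2,2-dimethyl-8-(3-methylbut-2-en-1-yl)-2H-chromen-6-yl](phenyl)methanone | CC(C)=CCc1c(OCOC)c(C(=O)c2ccccc2)c(OCOC)c2c1OC(C)(C)C=C2 | intermediate
17 | [5,7-dihydroxy-2,2-dimethyl-8-(3-methylbut-2-en-1-yl)-2H-chromen-6-yl](phenyl)methanone (CNP0169092.0) | CC(C)=CCc1c(O)c(C(=O)c2ccccc2)c(O)c2c1OC(C)(C)C=C2 | target

**Totals**
Total step count: 10. Longest linear sequence: 10 steps (1 to 17).

**Steps most likely to fail**

Step 1. The bis-protection is statistical, so the yield is capped near 40–45% and depends on chromatographic separation. The fallback sets out from 1 and returns at 10. Friedel–Crafts benzoylation of 1 (benzoyl chloride, AlCl3, nitrobenzene) gives (2,4,6-trihydroxyphenyl)(phenyl)methanone F1. Its most acidic, non-chelated para-OH is alkylated selectively with 9 (1.0 equiv DBU, CuCl2·2H2O cat., MeCN, 0 °C) to give [2,6-dihydroxy-4-[(2-methylbut-3-yn-2-yl)oxy]phenyl](phenyl)methanone F2. Protection of both chelated OH groups (NaH, MOMCl, DMF) then gives 10. This replaces statistical differentiation by acidity-based differentiation and bypasses steps 2–6.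

Step 8. The tertiary allyl ether of a para-acyl phenol can ionise and return 8 plus isoprene instead of rearranging. The fallback sets out from 8 and returns at 13. Mono-iodination of the symmetric phenol (N-iodosuccinimide, MeCN, 0 °C) gives [4-hydroxy-3-iodo-2,6-bis(methoxymethoxy)phenyl](phenyl)methanone F3. Stille coupling with tributyl(3-methylbut-2-en-1-yl)stannane (Pd(PPh3)4, DMF, 90 °C) couples at the unsubstituted allyl terminus and gives 13 directly, replacing the sigmatropic route by cross-coupling.

Step 9. The hindered mono-phenol may condense sluggishly, the enal may oligomerise, or a MOM group may be partly lost at 130 °C. The fallback sets out from 13 and returns at 16. O-Alkylation with 9 (DBU, CuCl2·2H2O cat., MeCN, 0 °C) gives [2,6-bis(methoxymethoxy)-3-(3-methylbut-2-en-1-yl)-4-[(2-methylbut-3-yn-2-yl)oxy]phenyl](phenyl)methanone F4. Heating in PhNEt2 at 140 °C triggers a propargyl Claisen rearrangement, a 1,5-hydrogen shift to the same ortho-quinone methide 15, and oxa-6π closure to 16. Here the C4–C4a bond is made intramolecularly.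

Further compounds
F1 | step 1 | (2,4,6-trihydroxyphenyl)(phenyl)methanone | O=C(c1ccccc1)c1c(O)cc(O)cc1O
F2 | step 1 | [2,6-dihydroxy-4-[(2-methylbut-3-yn-2-yl)oxy]phenyl](phenyl)methanone | O=C(c1ccccc1)c1c(O)cc(OC(C)(C)C#C)cc1O
F3 | step 8 | [4-hydroxy-3-iodo-2,6-bis(methoxymethoxy)phenyl](phenyl)methanone | O=C(c1ccccc1)c1c(OCOC)cc(O)c(I)c1OCOC
F4 | step 9 | [2,6-bis(methoxymethoxy)-3-(3-methylbut-2-en-1-yl)-4-[(2-methylbut-3-yn-2-yl)oxy]phenyl](phenyl)methanone | O=C(c1ccccc1)c1c(OCOC)cc(OC(C)(C)C#C)c(CC=C(C)C)c1OCOC
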